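**Retrosynthetic overview**

- The target (7-O-prenylkaempferide, an achiral flavonol) is cut last at the bond between pyranone C2 and the ipso carbon of the 4-methoxyphenyl ring. The forward step is an anodic dehydrogenative cross-coupling of 3,5-dihydroxy-7-(prenyloxy)chromone with anisole, with H2 as the only by-product and no activating group on either partner.
- Enabling feature: the 3-hydroxy-4-pyranone ring. Its enol (O3–H on C3=C2, flanked by ring O1) is the most easily oxidised site, and C2 is its only C–H carbon. Two-electron oxidation puts a cation on C2 (oxocarbenium through O1), the para carbon of anisole captures it, and enolisation restores the flavonol.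
- The C3 hydroxyl comes from nucleophilic epoxidation and isomerisation of the chromone C2=C3 bond, which tolerates the prenyl alkene. The prenyl ether is placed first, on the acidic 7-OH of 5,7-dihydroxychromone.
- Ring order: no ring is formed in the route. The benzopyranone bicycle comes from 5,7-dihydroxychromone and the third ring from anisole; they are joined in the last step.

Key step: step 3

Assumption: the target has no stereocentre and no configurable double bond (the prenyl alkene carries two methyl groups), so no stereocontrol is needed; 5,7-dihydroxychromone is taken as a catalogue compound.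

**Route**

Step 1
Reactants: 1 5,7-dihydroxy-4H-chromen-4-one (5,7-dihydroxychromone); 2 1-bromo-3-methylbut-2-ene (prenyl bromide)
Product: 3 5-hydroxy-7-[(3-methylbut-2-en-1-yl)oxy]-4H-chromen-4-one
Conditions: K2CO3 (1.2 equiv), 2 (1.1 equiv), acetone, reflux
Reagents that add atoms: none
Why: Williamson ether synthesis, in which K2CO3 deprotonates only the 7-OH (a vinylogous acid conjugated to C4=O) while the 5-OH stays locked in its hydrogen bond to C4=O, so SN2 attack on the primary allylic bromide should give the 7-O-prenyl ether alone; no stereocentre is formed.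

Step 2
Reactants: 3 5-hydroxy-7-[(3-methylbut-2-en-1-yl)oxy]-4H-chromen-4-one
Product: 5 3,5-dihydroxy-7-[(3-methylbut-2-en-1-yl)oxy]-4H-chromen-4-one, via epoxychromanone 4 (not isolated)
Conditions: t-BuOOH (5.5 M in decane, 1.5 equiv), DBU (0.3 equiv), CH2Cl2, 0 °C to rt; then PPTS (0.5 equiv), rt
Reagents that add atoms: tert-butyl hydroperoxide, CC(C)(C)OO
Why: Weitz–Scheffer nucleophilic epoxidation, in which the tert-butylperoxide anion adds to the electrophilic C2 of the chromone enone (left mostly un-ionised by the substoichiometric base) and the enolate closes the cis-fused epoxide 4 with loss of tert-butoxide, a nucleophilic oxidant that leaves the electron-rich prenyl alkene alone; mild acid then opens the acetal-type C2–O bond with help from O1 and loss of H3 gives the 3-hydroxy-4-pyranone, which erases both stereocentres of racemic 4.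

Step 3
Reactants: 5 3,5-dihydroxy-7-[(3-methylbut-2-en-1-yl)oxy]-4H-chromen-4-one; 6 anisole (methoxybenzene)
Product: 8 3,5-dihydroxy-2-(4-methoxyphenyl)-7-[(3-methylbut-2-en-1-yl)oxy]-4H-chromen-4-one, via chromane-3,4-dione 7 (not isolated)
Conditions: undivided cell, BDD anode, Pt cathode, 6 (10 equiv), 2,6-lutidine (1 equiv), Bu3MeN O3SOMe (0.1 M), HFIP, 25 °C, 3 mA cm−2, 2.1 F mol−1
Reagents that add atoms: none
Why: Proposed new method: the 3-hydroxy-4-pyranone enol of 5 (O3–H on C3=C2, ring O1) is the most easily oxidised group present, so proton-coupled loss of two electrons at the anode should give, via an O3/C2-delocalised radical, the C2 oxocarbenium ion of the chromane-3,4-dione, which anisole attacks through its para carbon in a Friedel–Crafts sense; loss of the arene proton gives dione 7, which enolises to the flavonol 8 while protons are reduced to H2 at the cathode. The closest known reaction type is the anodic dehydrogenative phenol–arene cross-coupling at boron-doped diamond in HFIP, and the C2 cation is the species through which flavonols are known to take up oxygen nucleophiles at C2 on anodic oxidation. No ring is closed and no stereocentre survives, since C2 of 7 becomes sp2 on enolisation. Site selectivity on 5 follows from C2 being the only C–H carbon of the enol π-system (C6 and C8 carry little spin or charge), and para selectivity on 6 from the methoxy group and the bulk of the electrophile. Chemoselectivity needs the enol to be oxidised before the prenyl alkene, the A-ring ether and anisole, which the lower potential of the lutidine-buffered enol and the low current density should secure, the buffer also keeping anodic acid away from the prenyl ether. Homo-coupling is countered by the excess of 6, and over-oxidation of 8 by stopping near 2 F mol−1 in HFIP, a solvent that damps further oxidation of coupled products.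

**Compound list**

1 | 5,7-dihydroxy-4H-chromen-4-one | O=c1ccoc2cc(O)cc(O)c12 | starting material
2 | 1-bromo-3-methylbut-2-ene (prenyl bromide) | CC(C)=CCBr | starting material
3 | 5-hydroxy-7-[(3-methylbut-2-en-1-yl)oxy]-4H-chromen-4-one | O=c1ccoc2cc(OCC=C(C)C)cc(O)c12 | intermediate
4 | cis-2,3-epoxy-5-hydroxy-7-[(3-methylbut-2-en-1-yl)oxy]chroman-4-one (racemic, one enantiomer drawn) | CC(C)=CCOc1cc(O)c2c(c1)O[C@H]1O[C@H]1C2=O | intermediate
5 | 3,5-dihydroxy-7-[(3-methylbut-2-en-1-yl)oxy]-4H-chromen-4-one | O=c1c(O)coc2cc(OCC=C(C)C)cc(O)c12 | intermediate
6 | anisole (methoxybenzene) | COc1ccccc1 | starting material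
7 | 5-hydroxy-2-(4-methoxyphenyl)-7-[(3-methylbut-2-en-1-yl)oxy]chromane-3,4-dione (racemic keto tautomer, no configuration assigned) | COc1ccc(cc1)C1Oc2cc(OCC=C(C)C)cc(O)c2C(=O)C1=O | intermediate
8 | 3,5-dihydroxy-2-(4-methoxyphenyl)-7-[(3-methylbut-2-en-1-yl)oxy]-4H-chromen-4-one | COc1ccc(-c2oc3cc(OCC=C(C)C)cc(O)c3c(=O)c2O)cc1 | target

**Step count and risks**

Total step count: 3. Longest linear sequence: 3 steps (1 → 3 → 5 → 8).

Steps most likely to fail:

Step 3 (proposed new method). Three processes may spoil it:
- over-oxidation of the product, whose conjugated aryl ring lowers its potential below that of 5;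
- loss of the prenyl group through acid formed at the anode;
- attack of the C2 cation on the A ring of a second molecule, or ortho attack on anisole.

The fallback forms the same C2–aryl bond by known chemistry and sets out from 5. Both hydroxyls are silylated (TBSOTf, 2,6-lutidine, CH2Cl2) to give 3,5-bis(tert-butyldimethylsilyloxy)-7-(prenyloxy)chromone F1. Directed C2 zincation with TMPZnCl·LiCl in THF gives the 2-chromonylzinc chloride F2. Negishi coupling with 4-iodoanisole (Pd(dba)2, tri(2-furyl)phosphine, THF, 50 °C) should give the bis-silyl ether of the target F3. TBAF/AcOH in THF at 0 °C then returns to the route at 8.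

Step 2. The nucleophilic epoxidation may stall if the 5-hydroxyl is deprotonated and the phenoxide deactivates the enone, or the pyranone ring may be opened by the basic peroxide before the epoxide closes. The fallback reverses the order of hydroxylation and prenylation and uses an electrophilic oxidant on a prenyl-free substrate. It sets out from 1:
- acetylation (Ac2O, pyridine, DMAP) gives 5,7-diacetoxychromone F4;
- dimethyldioxirane in acetone/CH2Cl2 gives the diacetoxy epoxychromanone F5, which cat. TsOH isomerises to 5,7-diacetoxy-3-hydroxychromone F6;
- methanolysis (K2CO3, MeOH) gives 3,5,7-trihydroxychromone F7;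
- alkylation with 2 (1.0 equiv, K2CO3 1.0 equiv, DMF, 0 °C to rt) should go to the most acidic 7-OH, as in standard 7-O-alkylations of flavonols with free 3- and 5-hydroxyls, and returns to the route at 5.

Step 1. Forcing the ambident phenoxide may lead to C-prenylation at C6/C8 or to a second alkylation at the chelated 5-OH. The fallback replaces the phenoxide alkylation by a Mitsunobu redox condensation on the neutral phenol. It sets out from 1 with 3-methylbut-2-en-1-ol, PPh3 and DIAD in THF (0 °C to rt), where only the acidic 7-OH is engaged, and returns to the route at 3; no new compound arises (F0).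

**Further compounds**

F1 | step 3 | 3,5-bis(tert-butyldimethylsilyloxy)-7-[(3-methylbut-2-en-1-yl)oxy]-4H-chromen-4-one | CC(C)=CCOc1cc(O[Si](C)(C)C(C)(C)C)c2c(c1)occ(O[Si](C)(C)C(C)(C)C)c2=O
F2 | step 3 | [3,5-bis(tert-butyldimethylsilyloxy)-7-[(3-methylbut-2-en-1-yl)oxy]-4-oxo-4H-chromen-2-yl]zinc chloride | CC(C)=CCOc1cc(O[Si](C)(C)C(C)(C)C)c2c(c1)oc([Zn]Cl)c(O[Si](C)(C)C(C)(C)C)c2=O
F3 | step 3 | 3,5-bis(tert-butyldimethylsilyloxy)-2-(4-methoxyphenyl)-7-[(3-methylbut-2-en-1-yl)oxy]-4H-chromen-4-one | COc1ccc(cc1)-c1oc2cc(OCC=C(C)C)cc(O[Si](C)(C)C(C)(C)C)c2c(=O)c1O[Si](C)(C)C(C)(C)C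
F4 | step 2 | 5,7-diacetoxy-4H-chromen-4-one | CC(=O)Oc1cc(OC(C)=O)c2c(c1)occc2=O
F5 | step 2 | cis-5,7-diacetoxy-2,3-epoxychroman-4-one (racemic, one enantiomer drawn) | CC(=O)Oc1cc(OC(C)=O)c2c(c1)O[C@H]1O[C@H]1C2=O
F6 | step 2 | 5,7-diacetoxy-3-hydroxy-4H-chromen-4-one | CC(=O)Oc1cc(OC(C)=O)c2c(c1)occ(O)c2=O
F7 | step 2 | 3,5,7-trihydroxy-4H-chromen-4-one | O=c1c(O)coc2cc(O)cc(O)c12
F0 | step 1 | none | none
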